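Numbering: C1 allyl bridgehead, C2=C3(OMe), C4 CH(OAc), C5 OMe bridgehead, C6 CH(aryl), C7 CH(CH3), C8 bridging ketone; exo means on the side of C8. The enol ether and the acetate are traced back to an exo,exo-3,4-diol, and the C3–C4 bond of that diol is the main cut.
What allows this cut: C3 and C4 are neighbouring oxygen-bearing carbons of the six-membered ring C1–C2–C3–C4–C5–C8, which sits on the cyclopentanone ring C1–C7–C6–C5–C8 through C1 and C5. Breaking C3–C4 leaves a formyl group on C5 and an acetaldehyde arm on C1 on the same (endo) face, a 1,6-dialdehyde.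
Further cuts: C5–C4 (formaldehyde aldol), C5–OMe (enolate hydroxylation, methylation), C1–allyl and C7–CH3 (conjugate addition and enolate alkylation), C1–C2 (Negishi coupling), C6–aryl (conjugate addition).
Forward: the five-membered ring is bought as an enantiopure silyloxycyclopentenone and substituted at C6, then at C7 and C1, then at C5. The six-membered ring is closed by SmI2 pinacol coupling, and orthoester opening, oxidation, ketalisation and loss of methanol finish the bridge.
Stereochemistry: C6 by addition anti to the silyloxy group (chirality transfer from the purchased enone), C7 anti to the C6 aryl group, C1 anti to the C7 methyl group, C5 anti to the C6 aryl group. C4 (with the transient C3) comes from the samarium-bridged cis coupling on the exo face, because the endo C7 methyl group closes the endo side at C3.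

Key step: step 11

Assumption: (4S)-4-[(tert-butyldimethylsilyl)oxy]cyclopent-2-en-1-one and (3,4-dimethoxyphenyl)magnesium bromide (THF solution) are taken as purchasable reagents.

Step 1
Reactants: 1 (4S)-4-[(tert-butyldimethylsilyl)oxy]cyclopent-2-en-1-one; 2 (3,4-dimethoxyphenyl)magnesium bromide
Product: 3 (3R,4S)-4-[(tert-butyldimethylsilyl)oxy]-3-(3,4-dimethoxyphenyl)cyclopentan-1-one
Conditions: 2 (1.5 equiv), CuBr·SMe2 (10 mol %), THF, −78 → −40 °C; aq. work-up
Reagents that add atoms: none
Why: Copper-catalysed conjugate addition of the aryl Grignard reagent, in which the aryl group enters the enone face opposite to the neighbouring silyloxy group and so sets the C6 stereocentre by transfer from the stereocentre of 1.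

Step 2
Reactants: 3
Product: 4 (4S)-4-(3,4-dimethoxyphenyl)cyclopent-2-en-1-one
Conditions: DBU (1.1 equiv), CH2Cl2, 0 °C, short reaction time
Reagents that add atoms: none
Why: E1cB β-elimination of the silyloxy group through the enolate on the methylene side, which places the double bond (future C1=C7) away from the aryl-bearing carbon and should leave the C6 stereocentre untouched as long as the contact with base is brief.

Step 3
Reactants: 4
Product: 5 (4S)-4-(3,4-dimethoxyphenyl)-2-iodocyclopent-2-en-1-one
Conditions: I2 (1.5 equiv), pyridine–CH2Cl2 (1:1), 0 °C → rt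
Reagents that add atoms: iodine, II
Why: α-Iodination of the enone by a Baylis–Hillman-type sequence (pyridine addition, iodination of the enolate, elimination), which functionalises only the α-carbon, the future C1.

Step 4
Reactants: 5; 6 tert-butyl bromoacetate
Product: 8 tert-butyl 2-[(3S)-3-(3,4-dimethoxyphenyl)-5-oxocyclopent-1-en-1-yl]acetate, via bromozinc ester enolate 7 (not isolated)
Conditions: 6, Zn dust (activated), THF, 40 °C; then 5, Pd(dba)2 (5 mol %), P(2-furyl)3 (10 mol %), THF, rt
Reagents that add atoms: none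
Why: Negishi cross-coupling of the Reformatsky reagent, in which zerovalent palladium inserts into the vinyl C–I bond, the zinc reagent transmetallates and reductive elimination forms the C1–C2 bond without a base that could touch the γ-stereocentre.

Step 5
Reactants: 8; 9 allyl bromide
Product: 11 tert-butyl 2-[(1R,2R,3S)-3-(3,4-dimethoxyphenyl)-2-methyl-5-oxo-1-(prop-2-en-1-yl)cyclopentyl]acetate, via lithium enolate 10 (not isolated)
Conditions: Me2CuLi (1.3 equiv, from MeLi and CuBr·SMe2), Et2O, −78 → −40 °C; then 9 (5 equiv), HMPA, THF, −40 → 0 °C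
Reagents that add atoms: lithium dimethylcuprate, [Li+].C[Cu-]C
Why: Conjugate addition followed by alkylation of the regiodefined enolate: methyl adds to C7 anti to the neighbouring C6 aryl group, and the tetrasubstituted enolate is then allylated at C1 anti to the new vicinal methyl group, so that allyl ends trans and the acetate arm cis to the methyl group on the quaternary C1.

Step 6
Reactants: 11
Product: 12 tert-butyl 2-[(1R,2R,3S,4S)-3-(3,4-dimethoxyphenyl)-4-hydroxy-2-methyl-5-oxo-1-(prop-2-en-1-yl)cyclopentyl]acetate
Conditions: KN(SiMe3)2 (1.1 equiv), THF, −78 °C; then 2-(phenylsulfonyl)-3-phenyloxaziridine (1.3 equiv), −78 °C; aq. work-up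
Reagents that add atoms: 2-(phenylsulfonyl)-3-phenyloxaziridine, O=S(=O)(c1ccccc1)N1OC1c1ccccc1
Why: Enolate hydroxylation with an N-sulfonyloxaziridine (Davis oxidation) at C5, the only enolisable ring position and far more acidic than the neopentyl ester methylene; the oxygen should arrive anti to the C6 aryl group, but this centre becomes planar again in step 8, so its configuration is of no consequence.

Step 7
Reactants: 12
Product: 13 tert-butyl 2-[(1R,2R,3S,4S)-3-(3,4-dimethoxyphenyl)-4-methoxy-2-methyl-5-oxo-1-(prop-2-en-1-yl)cyclopentyl]acetate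
Conditions: Me3OBF4 (3 equiv), 1,8-bis(dimethylamino)naphthalene (3 equiv), CH2Cl2, 0 °C → rt
Reagents that add atoms: trimethyloxonium tetrafluoroborate, C[O+](C)C.F[B-](F)(F)F
Why: O-Alkylation of the secondary ketol hydroxyl with a trialkyloxonium salt buffered by a non-nucleophilic amine, conditions that methylate without forming the enolate and therefore without ketol rearrangement or C-methylation.

Step 8
Reactants: 13
Product: 14 tert-butyl 2-[(1R,2R,3S,4S)-3-(3,4-dimethoxyphenyl)-4-(hydroxymethyl)-4-methoxy-2-methyl-5-oxo-1-(prop-2-en-1-yl)cyclopentyl]acetate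
Conditions: LiN(SiMe3)2 (1.2 equiv), THF, −78 → −40 °C; then CH2O (gas, from cracked paraformaldehyde), −78 °C; AcOH quench at −78 °C
Reagents that add atoms: formaldehyde, C=O
Why: Aldol addition of the α-methoxy ketone enolate (C5 is the only site, C1 being quaternary) to monomeric formaldehyde, which approaches anti to the vicinal C6 aryl group so that hydroxymethyl ends trans and methoxy cis to the aryl group at the quaternary C5.

Step 9
Reactants: 14
Product: 15 (2S,3S,4R,5R)-3-(3,4-dimethoxyphenyl)-5-(2-hydroxyethyl)-2-(hydroxymethyl)-2-methoxy-4-methyl-5-(prop-2-en-1-yl)cyclopentan-1-ol (either configuration at the carbinol carbon C8)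
Conditions: LiAlH4 (4 equiv), THF, 0 °C → rt; H2O then aq. NaOH work-up
Reagents that add atoms: none
Why: Hydride reduction of the tert-butyl ester and of the ketone in one operation, the configuration of the new C8 carbinol being irrelevant because it is reoxidised in the next step.

Step 10
Reactants: 15
Product: 16 (1S,2S,3R,4R)-2-(3,4-dimethoxyphenyl)-1-methoxy-3-methyl-5-oxo-4-(2-oxoethyl)-4-(prop-2-en-1-yl)cyclopentane-1-carbaldehyde
Conditions: (COCl)2 (5 equiv), DMSO (10 equiv), CH2Cl2, −78 °C; then Et3N (15 equiv), −78 → −20 °C; cold pH 7 buffer; crude product used at once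
Reagents that add atoms: none
Why: Swern oxidation, chosen because all three hydroxyls are converted into alkoxysulfonium ions before the base is added, so that no γ-hydroxy aldehyde is present to close to a lactol and be over-oxidised to a lactone.

Step 11
Reactants: 16
Product: 17 exo,exo-3,4-diol (1R,3S,4S,5S,6S,7R)-6-(3,4-dimethoxyphenyl)-3,4-dihydroxy-5-methoxy-7-methyl-1-(prop-2-en-1-yl)bicyclo[3.2.1]octan-8-one
Conditions: SmI2 (3 equiv, 0.1 M in THF), t-BuOH (2 equiv), THF, −78 °C, slow addition of 16; pH 7 buffer at −78 °C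
Reagents that add atoms: none
Why: Two single-electron transfers from divalent samarium turn the two aldehydes into ketyls that are held on one trivalent samarium centre and couple carbon to carbon, the closest known reaction type being the intramolecular pinacol coupling of a 1,6-dialdehyde to a cis-cyclohexane-1,2-diol. The C3–C4 bond closes the ring C1–C2–C3–C4–C5–C8 in a 6-exo-trig mode (ketyl carbon C4 onto the carbonyl carbon C3) across the cis-1,3 positions of the cyclopentanone. The samarium bridge between the two oxygens makes the diol cis, and the endo methyl group on C7, which lies under the C2–C3 edge, excludes an endo (axial) oxygen on C3, so the C3 oxygen should be equatorial-exo and the C4 oxygen axial-exo; coordination of the same metal to the C8 carbonyl oxygen, which only an exo C4 oxygen can reach, works in the same direction. The step needs the aldehydes to react ahead of the ketone, the C5 methoxy group and the allyl group: the ketone sits between two quaternary carbons and is reduced far more slowly at −78 °C, no HMPA is added so that neither reductive loss of methoxide nor ketyl–olefin closure onto the allyl group keeps pace with the six-ring closure, and the cold quench keeps the product aldolate (C4–O, C8=O) from retro-aldol opening.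

Step 12
Reactants: 17
Product: 19 (1R,3S,4S,5S,6S,7R)-6-(3,4-dimethoxyphenyl)-3-hydroxy-5-methoxy-7-methyl-8-oxo-1-(prop-2-en-1-yl)bicyclo[3.2.1]octan-4-yl acetate, via cyclic orthoacetate 18 (not isolated)
Conditions: MeC(OMe)3 (3 equiv), PPTS (5 mol %), CH2Cl2, rt; evaporate; then AcOH–H2O (4:1), 0 °C → rt
Reagents that add atoms: trimethyl orthoacetate, CC(OC)(OC)OC; water, O
Why: Cyclic orthoester formation on the cis-diol and acid hydrolysis, which by the established rule for cis-diol orthoesters on a chair opens to the axial ester and the equatorial alcohol, so that the acetate lands on the axial exo C4 oxygen while the β-hydroxy ketone is never exposed to base.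

Step 13
Reactants: 19
Product: 20 (1R,4R,5S,6S,7R)-6-(3,4-dimethoxyphenyl)-5-methoxy-7-methyl-3,8-dioxo-1-(prop-2-en-1-yl)bicyclo[3.2.1]octan-4-yl acetate
Conditions: Dess–Martin periodinane (1.5 equiv), CH2Cl2, 0 °C → rt
Reagents that add atoms: none
Why: Dess–Martin oxidation of the remaining equatorial C3 alcohol under nearly neutral conditions, which forestalls acetyl migration, while the endo C4–H lies close to the plane of the new carbonyl group and should not be lost by enolisation.

Step 14
Reactants: 20
Product: 21 (1R,4R,5S,6S,7R)-6-(3,4-dimethoxyphenyl)-3,3,5-trimethoxy-7-methyl-8-oxo-1-(prop-2-en-1-yl)bicyclo[3.2.1]octan-4-yl acetate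
Conditions: HC(OMe)3 (10 equiv), MeOH, camphorsulfonic acid (5 mol %), rt; Et3N quench
Reagents that add atoms: trimethyl orthoformate, COC(OC)OC; methanol, CO
Why: Acid-catalysed ketalisation with the orthoformate as water scavenger, selective for the C3 ketone because the C8 carbonyl group is shielded by the two quaternary bridgeheads, the exo aryl group and the exo acetate.

Step 15
Reactants: 21
Product: 22 (1S,4S,5S,6S,7R)-6-(3,4-dimethoxyphenyl)-3,5-dimethoxy-7-methyl-8-oxo-1-(prop-2-en-1-yl)bicyclo[3.2.1]oct-2-en-4-yl acetate (CNP0221003.1)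
Conditions: TMSOTf (1.2 equiv), iPr2NEt (1.5 equiv), CH2Cl2, −20 °C → rt
Reagents that add atoms: none
Why: Silyl triflate-mediated elimination of methanol from the dimethyl ketal (ketal-to-enol-ether conversion), in which the C3 methoxycarbenium ion gives up the well-aligned axial exo proton of the C2 methylene to the hindered amine rather than the endo C4–H, which lies near the nodal plane of the cation, so that the less substituted C2=C3 enol ether forms under basic conditions that the acid-labile product tolerates.

Compound list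
1 | (4S)-4-[(tert-butyldimethylsilyl)oxy]cyclopent-2-en-1-one | O=C1C=C[C@@H](O[Si](C)(C)C(C)(C)C)C1 | starting material
2 | (3,4-dimethoxyphenyl)magnesium bromide | COc1ccc([Mg]Br)cc1OC | starting material
3 | (3R,4S)-4-[(tert-butyldimethylsilyl)oxy]-3-(3,4-dimethoxyphenyl)cyclopentan-1-one (aryl trans to silyloxy) | O=C1C[C@H](O[Si](C)(C)C(C)(C)C)[C@@H](c2ccc(OC)c(OC)c2)C1 | intermediate
4 | (4S)-4-(3,4-dimethoxyphenyl)cyclopent-2-en-1-one | O=C1C=C[C@@H](c2ccc(OC)c(OC)c2)C1 | intermediate
5 | (4S)-4-(3,4-dimethoxyphenyl)-2-iodocyclopent-2-en-1-one | O=C1C(I)=C[C@@H](c2ccc(OC)c(OC)c2)C1 | intermediate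
6 | tert-butyl bromoacetate | CC(C)(C)OC(=O)CBr | starting material
7 | (2-tert-butoxy-2-oxoethyl)zinc bromide (Reformatsky reagent) | CC(C)(C)OC(=O)C[Zn]Br | intermediate (not isolated)
8 | tert-butyl 2-[(3S)-3-(3,4-dimethoxyphenyl)-5-oxocyclopent-1-en-1-yl]acetate | CC(C)(C)OC(=O)CC1=C[C@@H](c2ccc(OC)c(OC)c2)CC1=O | intermediate
9 | allyl bromide (3-bromoprop-1-ene) | C=CCBr | starting material
10 | lithium (3R,4S)-2-(2-tert-butoxy-2-oxoethyl)-4-(3,4-dimethoxyphenyl)-3-methylcyclopent-1-en-1-olate (methyl trans to aryl) | [Li+].CC(C)(C)OC(=O)CC1=C([O-])C[C@H](c2ccc(OC)c(OC)c2)[C@H]1C | intermediate (not isolated)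
11 | tert-butyl 2-[(1R,2R,3S)-3-(3,4-dimethoxyphenyl)-2-methyl-5-oxo-1-(prop-2-en-1-yl)cyclopentyl]acetate (allyl trans to methyl, methyl trans to aryl) | C=CC[C@@]1(CC(=O)OC(C)(C)C)[C@H](C)[C@@H](c2ccc(OC)c(OC)c2)CC1=O | intermediate
12 | tert-butyl 2-[(1R,2R,3S,4S)-3-(3,4-dimethoxyphenyl)-4-hydroxy-2-methyl-5-oxo-1-(prop-2-en-1-yl)cyclopentyl]acetate (hydroxyl trans to aryl expected; either epimer serves) | C=CC[C@@]1(CC(=O)OC(C)(C)C)[C@H](C)[C@@H](c2ccc(OC)c(OC)c2)[C@H](O)C1=O | intermediate
13 | tert-butyl 2-[(1R,2R,3S,4S)-3-(3,4-dimethoxyphenyl)-4-methoxy-2-methyl-5-oxo-1-(prop-2-en-1-yl)cyclopentyl]acetate | C=CC[C@@]1(CC(=O)OC(C)(C)C)[C@H](C)[C@@H](c2ccc(OC)c(OC)c2)[C@H](OC)C1=O | intermediate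
14 | tert-butyl 2-[(1R,2R,3S,4S)-3-(3,4-dimethoxyphenyl)-4-(hydroxymethyl)-4-methoxy-2-methyl-5-oxo-1-(prop-2-en-1-yl)cyclopentyl]acetate (hydroxymethyl trans, methoxy cis to aryl) | C=CC[C@@]1(CC(=O)OC(C)(C)C)[C@H](C)[C@@H](c2ccc(OC)c(OC)c2)[C@](OC)(CO)C1=O | intermediate
15 | (2S,3S,4R,5R)-3-(3,4-dimethoxyphenyl)-5-(2-hydroxyethyl)-2-(hydroxymethyl)-2-methoxy-4-methyl-5-(prop-2-en-1-yl)cyclopentan-1-ol (carbinol carbon C8 left undefined) | C=CC[C@@]1(CCO)[C@H](C)[C@@H](c2ccc(OC)c(OC)c2)[C@](OC)(CO)C1O | intermediate
16 | (1S,2S,3R,4R)-2-(3,4-dimethoxyphenyl)-1-methoxy-3-methyl-5-oxo-4-(2-oxoethyl)-4-(prop-2-en-1-yl)cyclopentane-1-carbaldehyde (keto dialdehyde) | C=CC[C@@]1(CC=O)[C@H](C)[C@@H](c2ccc(OC)c(OC)c2)[C@](OC)(C=O)C1=O | intermediate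
17 | (1R,3S,4S,5S,6S,7R)-6-(3,4-dimethoxyphenyl)-3,4-dihydroxy-5-methoxy-7-methyl-1-(prop-2-en-1-yl)bicyclo[3.2.1]octan-8-one (3-exo,4-exo-diol, 6-exo-aryl, 7-endo-methyl) | C=CC[C@]12C[C@H](O)[C@H](O)[C@](OC)(C1=O)[C@H](c1ccc(OC)c(OC)c1)[C@H]2C | intermediate
18 | cyclic methyl orthoacetate of 17 across the exo O3 and O4 (orthoester carbon undefined) | C=CC[C@]12C[C@@H]3OC(C)(OC)O[C@@H]3[C@](OC)(C1=O)[C@H](c1ccc(OC)c(OC)c1)[C@H]2C | intermediate (not isolated)
19 | (1R,3S,4S,5S,6S,7R)-6-(3,4-dimethoxyphenyl)-3-hydroxy-5-methoxy-7-methyl-8-oxo-1-(prop-2-en-1-yl)bicyclo[3.2.1]octan-4-yl acetate (3-exo-OH, 4-exo-OAc) | C=CC[C@]12C[C@H](O)[C@H](OC(C)=O)[C@](OC)(C1=O)[C@H](c1ccc(OC)c(OC)c1)[C@H]2C | intermediate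
20 | (1R,4R,5S,6S,7R)-6-(3,4-dimethoxyphenyl)-5-methoxy-7-methyl-3,8-dioxo-1-(prop-2-en-1-yl)bicyclo[3.2.1]octan-4-yl acetate (4-exo-OAc) | C=CC[C@]12CC(=O)[C@H](OC(C)=O)[C@](OC)(C1=O)[C@H](c1ccc(OC)c(OC)c1)[C@H]2C | intermediate
21 | (1R,4R,5S,6S,7R)-6-(3,4-dimethoxyphenyl)-3,3,5-trimethoxy-7-methyl-8-oxo-1-(prop-2-en-1-yl)bicyclo[3.2.1]octan-4-yl acetate | C=CC[C@]12CC(OC)(OC)[C@H](OC(C)=O)[C@](OC)(C1=O)[C@H](c1ccc(OC)c(OC)c1)[C@H]2C | intermediate
22 | (1S,4S,5S,6S,7R)-6-(3,4-dimethoxyphenyl)-3,5-dimethoxy-7-methyl-8-oxo-1-(prop-2-en-1-yl)bicyclo[3.2.1]oct-2-en-4-yl acetate (4-exo-OAc, 6-exo-aryl, 7-endo-methyl) | C=CC[C@]12C=C(OC)[C@H](OC(C)=O)[C@](OC)(C1=O)[C@H](c1ccc(OC)c(OC)c1)[C@H]2C | target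

Total step count: 15. Longest linear sequence: 15 steps (from 1 to 22; the route is fully linear).

Steps most likely to fail

Step 11. Electron transfer may run beyond the two aldehydes (reductive loss of the C5 methoxy group), the samarium aldolate may open by retro-aldol reaction, or the ketyls may couple without the samarium bridge and erode the cis/exo selectivity.

Step 15. Ionisation of the ketal may be diverted by the neighbouring acetate (acyloxonium participation and acetyl scrambling), or the proton may be lost toward C4 with loss of regiochemistry and of the C4 configuration. The fallback sets out from 20 and avoids any cationic intermediate. Kinetic deprotonation of the C2 methylene with KN(SiMe3)2 in THF/DMPU at −78 °C gives the potassium C2-enolate F1; the C4–H is equatorial and hindered, and the acetate methyl group is much less acidic. O-Methylation with methyl triflate comes back to the route at 22.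

Step 5. The 1,3-related C6 aryl group may compete with the vicinal C7 methyl group for control of the allylation face, and C-alkylation of the hindered enolate may be sluggish. The fallback reverses the order in which the two C1 substituents arrive and sets out from 5. Stille coupling with allyltributylstannane (Pd(PPh3)4, DMF) gives the 2-allyl enone F2. Me2CuLi then gives the lithium enolate F3, which is alkylated with tert-butyl bromoacetate 6 (HMPA, THF) and comes back to the route at 11. The acetate arm is then the group that enters last, so whichever face the last electrophile prefers, one of the two orders delivers 11.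

Further compounds
F1 | step 15 | potassium C2-enolate of 20 (C2=C3 enolate, 4-exo-OAc) | [K+].C=CC[C@]12C=C([O-])[C@H](OC(C)=O)[C@](OC)(C1=O)[C@H](c1ccc(OC)c(OC)c1)[C@H]2C
F2 | step 5 | (4S)-4-(3,4-dimethoxyphenyl)-2-(prop-2-en-1-yl)cyclopent-2-en-1-one | C=CCC1=C[C@@H](c2ccc(OC)c(OC)c2)CC1=O
F3 | step 5 | lithium (3R,4S)-4-(3,4-dimethoxyphenyl)-3-methyl-2-(prop-2-en-1-yl)cyclopent-1-en-1-olate | [Li+].C=CCC1=C([O-])C[C@H](c2ccc(OC)c(OC)c2)[C@H]1C
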